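# Total synthesis of marchantin C: ring B and the macrocycle closed together by an intramolecular Diels–Alder reaction

## Analysis of the target

- **Ring system.** Marchantin C (24) is a macrocyclic bis(bibenzyl). Four benzene rings form one loop through two diaryl ether oxygens (ring A–O–ring B, ring C–O–ring D) and two CH2CH2 bridges (ring B–ring C, ring D–ring A). The shortest circuit holds 18 atoms.
- **Substitution patterns.** Ring A is 1,2,4-trisubstituted, with OH para to its arm and the ether oxygen ortho to the OH. Ring B is a para-phenylene. Ring C is 1,2,3-trisubstituted, with the ether oxygen wedged between its OH and its arm. Ring D is a meta-phenylene.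
- **Stereochemistry.** There is no stereocentre and no defined double bond, so nothing has to be controlled or related. A stereocentre formed on the way only has to disappear again.
- **Sensitive groups.** The two phenols each sit ortho to an aryloxy group and are easily oxidised, as are the benzylic CH2 groups para to oxygen. The phenols therefore travel as methyl ethers until the last step.
- **Difficulty.** An 18-membered cyclophane with little slack has to be closed against oligomerisation. Two different diaryl ethers are also needed, and one of them is flanked on both sides.
- **Feature used.** Ring B carries the oxygen to ring A at C1 and the benzylic carbon of the bridge to ring C at C4. A butadiene oxygenated at C2 leaves exactly this 1,4 pattern when it adds to an acyl-activated alkene, provided the benzylic carbon is a ketone for a time.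

## Retrosynthetic reasoning

**24 ⇒ 23.** The two phenolic O–H bonds go back to O–CH3 bonds. These methyl ethers come with the arenes 1 and 8 and survive every condition of the route. Their Lewis acid cleavage at the end leaves the diaryl ethers and the bridges alone.

**23 ⇒ 21 (through 22).** The bridge carbon on ring B is raised to a ketone. The activating group of a dienophile must sit at exactly this carbon. A ketone conjugated to a para-aryloxyphenyl ring can be removed in one ionic hydrogenation through carbinol 22.

**21 ⇒ 19 (through 20).** Ring B is taken back by four hydrogens to the 4-acyl-1-aryloxycyclohexene 19. The arene becomes a ring that a cycloaddition can build, and the aryl C–O bond to ring A becomes an enol ether bond. The forward dehydrogenation is driven by aromaticity and erases the stereocentre.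

**19 ⇒ 18.** The bonds C3–C4 and C5–C6 of the cyclohexene are cut in a retro-[4+2]. C6, C1, C2 and C3 become a butadiene with the ring A oxygen on its second carbon. C4 and C5 become the alkene of a vinyl ketone.
- No other cut opens the six-membered ring and the 18-membered ring at once.
- No other cut removes the need for an aryl C–O coupling at ring B.
- The forward step must give the 1,4 orientation and must beat oligomerisation.

**18 ⇒ 17 ⇒ 16.** The enone is masked as a silyl-protected allylic alcohol. A ketone would not survive the carbonyl methylenation that makes the diene. It is therefore released afterwards, under basic and then buffered neutral conditions that spare the enol ether.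

**16 ⇒ 15.** The C=CH2 bond on the oxygen-bearing diene carbon is traced to an ester C=O. The dienyl ether thus derives from an aryl acrylate by titanium methylenation. The difficult O–C(sp2) bond becomes an ordinary acylation.

**15 ⇒ 14 ⇒ 12 + 13.** The O–Si bond and then the O–acyl bond are cut. The forward acylation must choose the phenol of 12 over its secondary alcohol. The large difference in acidity makes this possible.

**12 ⇒ 11 ⇒ 10 ⇒ 9.** The vinyl–carbinol C–C bond is cut to the arylacetaldehyde 11. The extra carbon of 11 is then cut back to the benzaldehyde 9 through enol ether 10. One acid treatment frees both the aldehyde and the ring A phenol, so the phenol protecting group costs no step of its own.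

**9 ⇒ 7 + 8.** The hindered ring C–O bond is cut on the ring C side, because the formyl group of 8 activates its fluorine for addition–elimination. If ring D still carried a formyl group at this stage, the product would hold two aryl aldehydes that no reagent could distinguish. The ring A–ring D bridge is therefore built first.

**7 ⇒ 6 ⇒ 2 + 4 (through 5); 2 ⇒ 1; 4 ⇒ 3.** The bridge is cut at its central bond to an olefination followed by hydrogenation. This places the only hydrogenation before any vinyl group exists. Ring D enters as the benzylic alcohol 3, which gives phosphonium salt 4 in one step with its phenol free. Ring A enters as 1, with its phenol capped in 2.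

## Alternatives that were turned down

**Alternative 1:**
- **Disconnection.** The ring C oxygen–ring D carbon bond is cut. This gives the seco phenol A1, whose ring D carries fluorine at the future ether carbon and a nitro group para to it.
- **Forward key step.** Carbonate base forms the ring C phenoxide, which adds to the fluorinated carbon. The nitro group stabilises the adduct, and loss of fluoride gives the nitro macrocycle A2.
- **In favour.** Intramolecular SNAr is among the most dependable closures of cyclophane diaryl ethers. All four rings are bought as arenes. The crowded ether is made where intramolecularity helps most.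
- **Against.**
  - The nucleophile is flanked by OMe and by the arm.
  - The nitro group is absent from 24, so it costs reduction, diazotisation and hydrodediazoniation after closure.
  - It rules out catalytic hydrogenation of stilbene bridges during assembly.
  - It acidifies the neighbouring benzylic CH2 under the basic closure conditions.
  - The ring A–ring B ether still needs a coupling of its own.
- **Comparison.** This plan is stronger on the certainty of ring closure. The chosen plan instead offers a closure whose helper group leaves in one step, a ring B ether made without any aryl C–O coupling, and two rings formed in one event.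

**Alternative 2:**
- **Disconnection.** Ring C is taken back to a cyclohexenone, and its C–C bond between the oxygen-bearing and the arm-bearing carbon is cut. This gives the 22-membered 1,5-diketone A3.
- **Forward key step.** Base enolises the CH2 between the ring D oxygen and one ketone. The enolate attacks the other ketone across the ring and water is lost. The product is A4, a 2-aryloxy-3-alkylcyclohex-2-enone inside an 18-membered ring, and dehydrogenation then gives ring C.
- **In favour.** The crowded ether shrinks to a simple phenol alkylation. The ring C phenol arrives unprotected. A flexible 22-membered ring is easier to close than the final one.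
- **Against.**
  - A separate macrocyclisation must come first, so the aldol saves no ring closure.
  - A3 has four enolisable positions.
  - A second six-membered aldol mode, starting from the CH2 of the ring B arm, is just as accessible geometrically.
  - Dehydration has to form a tetrasubstituted alkene.
  - The ring A–ring B ether still has to be coupled.
- **Comparison.** This plan is stronger at the hindered ether and at protecting-group economy on ring C. The chosen plan merges macrocyclisation and ring construction in one step, and its regiochemistry rests on one clear donor–acceptor match.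

**Alternative 3:**
- **Disconnection.** The ring B oxygen–ring A carbon bond is cut. This gives the seco bis(phenol) A5, with ring A as a 2,6-dibromophenol and ring B as a 2,6-dichlorophenol.
- **Forward key step.** Tl(NO3)3 (trivalent thallium) oxidises the more easily oxidised dibromophenol. The ring B phenol oxygen adds at a bromine-bearing ortho carbon. Zinc reduces the dienone with loss of bromide and gives A6.
- **In favour.** The step mirrors a plausible biogenesis and needs no preformed coupling partners. The ring A phenol stays free, and the seco compound is short to assemble.
- **Against.**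
  - Four halogens must be installed, and three must later be removed by hydrogenolysis.
  - A toxic metal is used stoichiometrically.
  - The roles of the two phenols depend on a small difference in oxidation potential.
  - Solvent capture of the oxidised ring competes with an 18-membered closure.
  - Ring C and the benzylic positions face a strong two-electron oxidant.
- **Comparison.** The two plans are about level in step count after closure, and this one is shorter before it. The chosen plan offers frontier-orbital regiocontrol, neutral closure conditions and no halogen traffic.

Key step: step 14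

Remark on the chemistry: the target has no stereocentre. The chiral intermediates 12, 14 to 17, 19 and 22 are racemic, and 6 and 10 are E/Z mixtures, so their SMILES carry no stereodescriptors.

## Route

Step 1
Reactants: 1 isovanillin (3-hydroxy-4-methoxybenzaldehyde)
Product: 2 4-methoxy-3-(methoxymethoxy)benzaldehyde
Conditions: MOMCl, iPr2NEt, CH2Cl2, 0 °C to rt
Reagents that add atoms: chloromethyl methyl ether, COCCl
Why: Williamson-type O-alkylation of the phenol by a very reactive α-chloro ether, with the aldehyde inert. The MOM acetal withstands ylides, H2 over Pd/C and hot carbonate, and it leaves in the acid treatment of step 7, so it needs no deprotection step of its own.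

Step 2
Reactants: 3 3-hydroxybenzyl alcohol
Product: 4 (3-hydroxybenzyl)triphenylphosphonium bromide
Conditions: Ph3P·HBr, MeCN, reflux
Reagents that add atoms: triphenylphosphine hydrobromide, [Br-].c1ccc(cc1)[PH+](c1ccccc1)c1ccccc1
Why: Direct phosphonium salt formation from a benzylic alcohol, in which HBr activates the OH as water and Ph3P takes the benzylic carbon. The phenol does not react and needs no protection.

Step 3
Reactants: 2 4-methoxy-3-(methoxymethoxy)benzaldehyde; 4 (3-hydroxybenzyl)triphenylphosphonium bromide
Product: 6 3-{2-[4-methoxy-3-(methoxymethoxy)phenyl]ethenyl}phenol (E/Z mixture), via potassium phenoxide ylide 5 (not isolated)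
Conditions: 4, KOtBu (2.2 equiv), THF, 0 °C; then 2, 0 °C to rt
Reagents that add atoms: none
Why: Wittig olefination with a semistabilised benzylic ylide; the first equivalent of base goes to the phenol and the second forms ylide 5, whose phenoxide is a spectator. The E/Z ratio is irrelevant because step 4 saturates the double bond.

Step 4
Reactants: 6 3-{2-[4-methoxy-3-(methoxymethoxy)phenyl]ethenyl}phenol
Product: 7 3-{2-[4-methoxy-3-(methoxymethoxy)phenyl]ethyl}phenol
Conditions: H2 (1 atm), 10% Pd/C, EtOAc, rt
Reagents that add atoms: none
Why: Heterogeneous catalytic hydrogenation of a stilbene; the aryl ethers, the MOM acetal and the phenol are inert in neutral EtOAc. The step is placed before any vinyl group exists.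

Step 5
Reactants: 7 3-{2-[4-methoxy-3-(methoxymethoxy)phenyl]ethyl}phenol; 8 2-fluoro-3-methoxybenzaldehyde
Product: 9 3-methoxy-2-(3-{2-[4-methoxy-3-(methoxymethoxy)phenyl]ethyl}phenoxy)benzaldehyde
Conditions: K2CO3, DMF, 120 °C
Reagents that add atoms: none
Why: Nucleophilic aromatic substitution by addition–elimination; the ortho formyl group stabilises the anionic adduct and fluoride is the best leaving group for this mechanism. Only the ring D phenol is free, so one ether forms and 9 holds a single aldehyde.

Step 6
Reactants: 9 3-methoxy-2-(3-{2-[4-methoxy-3-(methoxymethoxy)phenyl]ethyl}phenoxy)benzaldehyde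
Product: 10 methyl enol ether of the homologated aldehyde, ring C arm CH=CH–OMe (E/Z mixture)
Conditions: MeOCH2PPh3Cl, KOtBu, THF, 0 °C to rt
Reagents that add atoms: (methoxymethyl)triphenylphosphonium chloride, [Cl-].COC[P+](c1ccccc1)(c1ccccc1)c1ccccc1
Why: Wittig reaction of a non-enolisable aldehyde with the methoxymethylidene ylide, the usual first half of a one-carbon aldehyde homologation. The geometry is lost in step 7.

Step 7
Reactants: 10 methyl enol ether (E/Z mixture)
Product: 11 (2-{3-[2-(3-hydroxy-4-methoxyphenyl)ethyl]phenoxy}-3-methoxyphenyl)acetaldehyde
Conditions: 2 M aq HCl, THF, 50 °C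
Reagents that add atoms: water, O
Why: Acid hydrolysis of two acetal-type groups at once: C-protonation of the enol ether and capture by water give the arylacetaldehyde, and the MOM acetal is cleaved to the ring A phenol. Methyl and diaryl ethers are stable to dilute aqueous acid.

Step 8
Reactants: 11 (2-{3-[2-(3-hydroxy-4-methoxyphenyl)ethyl]phenoxy}-3-methoxyphenyl)acetaldehyde
Product: 12 rac-5-(2-{3-[2-(2-hydroxybut-3-en-1-yl)-6-methoxyphenoxy]phenyl}ethyl)-2-methoxyphenol
Conditions: CH2=CHMgBr (3 equiv), THF, −78 to 0 °C
Reagents that add atoms: vinylmagnesium bromide, C=C[Mg]Br
Why: Grignard 1,2-addition; the first equivalent deprotonates the phenol to an inert magnesium phenoxide, and the low temperature favours addition over enolisation. The carbinol stereocentre forms as a racemate, is not controlled and is destroyed in step 13.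

Step 9
Reactants: 12 rac-phenol allylic alcohol; 13 acryloyl chloride
Product: 14 rac-5-(2-{3-[2-(2-hydroxybut-3-en-1-yl)-6-methoxyphenoxy]phenyl}ethyl)-2-methoxyphenyl acrylate
Conditions: 1 M aq NaOH, Bu4NHSO4 (cat.), CH2Cl2, 0 °C
Reagents that add atoms: none
Why: Phase-transfer Schotten–Baumann acylation; dilute hydroxide ionises only the phenol, and its ion pair is acylated in the organic layer. The neutral secondary alcohol reacts far more slowly.

Step 10
Reactants: 14 rac-aryl acrylate allylic alcohol
Product: 15 rac-aryl acrylate with the allylic alcohol as its tert-butyldimethylsilyl ether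
Conditions: TBSOTf, 2,6-lutidine, CH2Cl2, −78 to 0 °C
Reagents that add atoms: tert-butyldimethylsilyl triflate, CC(C)(C)[Si](C)(C)OS(=O)(=O)C(F)(F)F
Why: Silylation of a secondary alcohol with a silyl triflate and a hindered, non-nucleophilic base, chosen because a nucleophilic amine would attack the activated aryl acrylate. The silyl ether removes the OH proton that would consume Cp2TiMe2.

Step 11
Reactants: 15 rac-aryl acrylate TBS ether
Product: 16 rac-2-aryloxybuta-1,3-diene TBS ether (ring A oxygen on C2 of the butadiene)
Conditions: Cp2TiMe2 (2.5 equiv), BHT (cat.), toluene, 70 °C, dark
Reagents that add atoms: Cp2TiMe2, C[Ti+2]C.c1cc[cH-]c1.c1cc[cH-]c1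
Why: Petasis methylenation; thermolysis of Cp2TiMe2 gives the titanium methylidene, which adds [2+2] to the ester C=O and cycloreverts, driven by the Ti=O bond. Aryl esters and α,β-unsaturated esters both give enol ethers in this reaction without conjugate addition. The silyl ether and aryl ethers are inert, and the isolated vinyl group can only undergo degenerate methylene exchange.

Step 12
Reactants: 16 rac-2-aryloxybutadiene TBS ether
Product: 17 rac-2-aryloxybutadiene allylic alcohol
Conditions: TBAF, THF, 0 °C
Reagents that add atoms: none
Why: Fluoride desilylation driven by the Si–F bond. The basic, acid-free medium leaves the acid-labile dienyl ether intact.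

Step 13
Reactants: 17 rac-2-aryloxybutadiene allylic alcohol
Product: 18 1-[2-(3-{2-[3-(buta-1,3-dien-2-yloxy)-4-methoxyphenyl]ethyl}phenoxy)-3-methoxyphenyl]but-3-en-2-one
Conditions: Dess–Martin periodinane, NaHCO3, CH2Cl2, 0 °C
Reagents that add atoms: none
Why: Dess–Martin oxidation of a secondary allylic alcohol under bicarbonate buffer; it is fast at 0 °C, neutral, and tolerant of enol ethers and electron-rich arenes. It removes the carbinol stereocentre, and 18 is kept cold and dilute and used at once.

Step 14
Reactants: 18 open-chain 2-aryloxybutadiene benzyl vinyl ketone
Product: 19 racemic macrocycle with ring B as a 4-acyl-1-aryloxycyclohexene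
Conditions: BHT (cat.), toluene (1 mM, syringe-pump addition), 110 °C
Reagents that add atoms: none
Why: This is a normal-electron-demand Diels–Alder reaction, concerted but asynchronous: the oxygen-raised HOMO of the 2-aryloxydiene meets the LUMO of the vinyl ketone, and the bond from the diene CH2 next to the oxygen-bearing carbon (largest HOMO coefficient) to the enone β-carbon (largest LUMO coefficient) forms ahead of the other. The closest known reaction types are the type 2 intramolecular Diels–Alder reaction (tether on C2 of the diene) with long tethers, Diels–Alder macrocyclisations followed by aromatisation to a cyclophane arene, and the 1,4-selective intermolecular additions of 2-alkoxy- and 2-silyloxybutadienes to enones. The six-membered ring closes by suprafacial union of the four diene carbons with the two alkene carbons, forming C3–C4 and C5–C6 of the future ring B. The 18-membered ring closes in the same event, because a 14-atom tether runs from C1 through the ring A oxygen to the acyl carbon on C4; the product is a bicyclo[14.2.2] frame whose bridgehead enol ether double bond lies in a ring far too large for Bredt strain. The one new stereocentre, C4, has no controlling element and forms as a racemate, which is harmless because step 15 flattens it, and endo or exo approach is equally without consequence. The first required selectivity is 1,4 over 1,3 orientation, which the matched donor and acceptor polarisation secures and the tether does not oppose, since it spans the para positions just as it does in 24. The second is ring closure over oligomerisation, secured by holding free 18 at or below millimolar level through slow addition. BHT holds back radical polymerisation of the enone, and neutral toluene spares the enol ether.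

Step 15
Reactants: 19 racemic cyclohexenyl ether macrocycle
Product: 21 macrocyclic aryl ketone (marchantin C dimethyl ether with C=O on the bridge carbon next to ring B), via cyclohexadiene 20 (not isolated)
Conditions: DDQ (2.3 equiv), 4 Å MS, 1,4-dioxane, rt to 80 °C
Reagents that add atoms: none
Why: Quinone dehydrogenation; hydride abstraction from the allylic C3–H gives an oxygen-stabilised allyl cation, and loss of the acidic C4–H gives the push–pull diene 20. A second equivalent of DDQ completes aromatisation. The gain in aromaticity drives the step and the stereocentre vanishes.

Step 16
Reactants: 21 macrocyclic aryl ketone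
Product: 23 marchantin C dimethyl ether, via benzylic carbinol 22 (not isolated)
Conditions: Et3SiH (5 equiv), CF3CO2H, CH2Cl2, 0 °C to rt
Reagents that add atoms: none
Why: Ionic hydrogenation (Kursanov–Parnes); the protonated aryl ketone takes hydride to give carbinol 22, which ionises to a benzylic cation stabilised by the para aryloxy group and takes a second hydride. Diaryl and methyl ethers are inert.

Step 17
Reactants: 23 marchantin C dimethyl ether
Product: 24 marchantin C
Conditions: BBr3 (6 equiv), CH2Cl2, −78 °C to rt; then H2O
Reagents that add atoms: none
Why: Lewis acid cleavage of aryl methyl ethers; bromide attacks the methyl carbon of the boron-complexed ether and hydrolysis frees the phenols. Diaryl ethers offer no sp3 carbon to attack and survive.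

## Compound list

1 | isovanillin (3-hydroxy-4-methoxybenzaldehyde) | COc1ccc(C=O)cc1O | starting material
2 | 4-methoxy-3-(methoxymethoxy)benzaldehyde | COCOc1cc(C=O)ccc1OC | intermediate
3 | 3-hydroxybenzyl alcohol | OCc1cccc(O)c1 | starting material
4 | (3-hydroxybenzyl)triphenylphosphonium bromide | [Br-].Oc1cccc(C[P+](c2ccccc2)(c2ccccc2)c2ccccc2)c1 | intermediate
5 | potassium 3-[(triphenylphosphoranylidene)methyl]phenoxide (ylide, not isolated) | [K+].[O-]c1cccc(C=P(c2ccccc2)(c2ccccc2)c2ccccc2)c1 | intermediate
6 | 3-{2-[4-methoxy-3-(methoxymethoxy)phenyl]ethenyl}phenol (E/Z mixture) | COCOc1cc(C=Cc2cccc(O)c2)ccc1OC | intermediate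
7 | 3-{2-[4-methoxy-3-(methoxymethoxy)phenyl]ethyl}phenol | COCOc1cc(CCc2cccc(O)c2)ccc1OC | intermediate
8 | 2-fluoro-3-methoxybenzaldehyde | COc1cccc(C=O)c1F | starting material
9 | 3-methoxy-2-(3-{2-[4-methoxy-3-(methoxymethoxy)phenyl]ethyl}phenoxy)benzaldehyde | COCOc1cc(CCc2cccc(Oc3c(OC)cccc3C=O)c2)ccc1OC | intermediate
10 | 1-methoxy-3-(2-methoxyethenyl)-2-(3-{2-[4-methoxy-3-(methoxymethoxy)phenyl]ethyl}phenoxy)benzene (E/Z mixture) | COCOc1cc(CCc2cccc(Oc3c(OC)cccc3C=COC)c2)ccc1OC | intermediate
11 | (2-{3-[2-(3-hydroxy-4-methoxyphenyl)ethyl]phenoxy}-3-methoxyphenyl)acetaldehyde | COc1ccc(CCc2cccc(Oc3c(OC)cccc3CC=O)c2)cc1O | intermediate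
12 | rac-5-(2-{3-[2-(2-hydroxybut-3-en-1-yl)-6-methoxyphenoxy]phenyl}ethyl)-2-methoxyphenol | COc1ccc(CCc2cccc(Oc3c(OC)cccc3CC(O)C=C)c2)cc1O | intermediate
13 | acryloyl chloride | C=CC(=O)Cl | starting material
14 | rac-5-(2-{3-[2-(2-hydroxybut-3-en-1-yl)-6-methoxyphenoxy]phenyl}ethyl)-2-methoxyphenyl acrylate | COc1ccc(CCc2cccc(Oc3c(OC)cccc3CC(O)C=C)c2)cc1OC(=O)C=C | intermediate
15 | rac-tert-butyldimethylsilyl ether of 14 | COc1ccc(CCc2cccc(Oc3c(OC)cccc3CC(O[Si](C)(C)C(C)(C)C)C=C)c2)cc1OC(=O)C=C | intermediate
16 | rac-buta-1,3-dien-2-yl aryl ether with the TBS-protected allylic alcohol | COc1ccc(CCc2cccc(Oc3c(OC)cccc3CC(O[Si](C)(C)C(C)(C)C)C=C)c2)cc1OC(=C)C=C | intermediate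
17 | rac-1-[2-(3-{2-[3-(buta-1,3-dien-2-yloxy)-4-methoxyphenyl]ethyl}phenoxy)-3-methoxyphenyl]but-3-en-2-ol | COc1ccc(CCc2cccc(Oc3c(OC)cccc3CC(O)C=C)c2)cc1OC(=C)C=C | intermediate
18 | 1-[2-(3-{2-[3-(buta-1,3-dien-2-yloxy)-4-methoxyphenyl]ethyl}phenoxy)-3-methoxyphenyl]but-3-en-2-one | C=CC(=C)Oc1cc(ccc1OC)CCc1cccc(c1)Oc1c(OC)cccc1CC(=O)C=C | intermediate
19 | racemic macrocycle, ring B as 4-acyl-1-aryloxycyclohexene | COc1ccc2cc1OC1=CCC(CC1)C(=O)Cc1cccc(OC)c1Oc1cccc(c1)CC2 | intermediate
20 | macrocycle, ring B as 4-acyl-1-aryloxycyclohexa-1,3-diene (not isolated) | COc1ccc2cc1OC1=CC=C(CC1)C(=O)Cc1cccc(OC)c1Oc1cccc(c1)CC2 | intermediate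
21 | macrocyclic aryl ketone (marchantin C dimethyl ether with C=O next to ring B) | COc1ccc2cc1Oc1ccc(cc1)C(=O)Cc1cccc(OC)c1Oc1cccc(c1)CC2 | intermediate
22 | racemic macrocyclic benzylic carbinol (not isolated) | COc1ccc2cc1Oc1ccc(cc1)C(O)Cc1cccc(OC)c1Oc1cccc(c1)CC2 | intermediate
23 | marchantin C dimethyl ether | COc1ccc2cc1Oc1ccc(cc1)CCc1cccc(OC)c1Oc1cccc(c1)CC2 | intermediate
24 | marchantin C | Oc1ccc2cc1Oc1ccc(cc1)CCc1cccc(O)c1Oc1cccc(c1)CC2 | target

## Step count and least certain steps

Total step count: 17. Longest linear sequence: 16 steps (1 to 24 through steps 1 and 3 to 17). Step 2 is the only side branch.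

**Step 14 (key step).** The transition state for an 18-membered closure has a low effective molarity, so the unimolecular reaction may be slow at 110 °C.
- What may go wrong:
  - Intermolecular cycloaddition, enone polymerisation or slow thermal decay of the vinyl ketone may then outrun closure.
  - Another possible leak is addition of the enone as an oxadiene to the enol ether double bond.
  - Loss of the 1,4 orientation is the least likely failure.
- Fallback: the macrocycle is closed at the ring B–ring C bridge by carbonyl coupling instead. It sets out from 9.
  - Aqueous HCl in THF removes the MOM group and gives phenol aldehyde F1.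
  - SNAr with 4-fluorobenzaldehyde (K2CO3, DMF, 120 °C) gives dialdehyde F2.
  - Intramolecular McMurry coupling with low-valent titanium (TiCl4, Zn, THF, reflux, high dilution) gives macrocyclic stilbene F3.
  - H2 over Pd/C saturates F3, and the sequence rejoins the route at 23.

**Step 11.**
- What may go wrong:
  - The acrylate may polymerise at 70 °C.
  - The activated aryl ester may suffer acyl–oxygen cleavage by titanium species.
  - The dienyl ether may hydrolyse on acidic adsorbents or dimerise on concentration.
- Fallback: the diene is made by elimination rather than by carbonyl methylenation. It sets out from 15.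
  - K2CO3 in MeOH cleaves the acrylate and gives silyl-protected phenol F4.
  - Mitsunobu etherification (PPh3, DIAD, THF) with 1,4-dibromobutan-2-ol gives dibromide F5.
  - KOtBu in THF at 0 °C effects two E2 eliminations, the classical route from β-haloethyl aryl ethers to aryl vinyl ethers. The sequence rejoins the route at 16.

**Step 15.**
- What may go wrong:
  - The acidic hydroquinone and traces of water may hydrolyse the enol ether, which would open the macrocycle.
  - The first hydride abstraction next to the acyl-bearing carbon may need forcing.
  - Forcing invites dehydrogenation of the ring A–ring D bridge para to the methoxy group. The ionic hydrogenation of step 16 should reverse that over-oxidation.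
- Fallback: bromination and dehydrobromination replace the first dehydrogenation. It sets out from 19.
  - Br2 (1 equiv) in CH2Cl2 at −78 °C adds to the enol ether double bond and gives dibromide F6.
  - DBU removes two HBr and moves the diene into conjugation with the ketone, which rejoins the route at 20.
  - MnO2 then takes 20 on to 21.

**Step 7.**
- What may go wrong:
  - During the time needed for MOM cleavage, the arylacetaldehyde may self-condense by aldol reaction.
  - The aldehyde may also cyclodehydrate onto ring D ortho to the ether oxygen in a seven-membered closure.
  - The MOM group may come off only partly.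
- Fallback: deprotection is separated from release of the aldehyde. It sets out from 10.
  - Catalytic TsOH in MeOH adds methanol to the enol ether and transacetalises the MOM group. This gives the stable phenol dimethyl acetal F7.
  - Brief treatment with Amberlyst-15 in wet acetone at rt frees the aldehyde, and the sequence rejoins the route at 11.

**Step 5.**
- What may go wrong:
  - The fluorine is flanked by two ortho groups, and the methoxy group feeds electron density into the adduct, so substitution may be sluggish.
  - The aldehyde may degrade at the temperature then required.
- Fallback: a copper-catalysed Ullmann ether synthesis replaces the uncatalysed substitution. It sets out from 7 and uses 2-bromo-3-methoxybenzaldehyde, CuI, N,N-dimethylglycine and Cs2CO3 in 1,4-dioxane at 90 °C. It rejoins the route at 9 and makes no new compound (F0).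

## Further compounds

F1 | step 14 | 2-{3-[2-(3-hydroxy-4-methoxyphenyl)ethyl]phenoxy}-3-methoxybenzaldehyde | COc1ccc(CCc2cccc(Oc3c(OC)cccc3C=O)c2)cc1O
F2 | step 14 | 2-(3-{2-[3-(4-formylphenoxy)-4-methoxyphenyl]ethyl}phenoxy)-3-methoxybenzaldehyde | COc1ccc(CCc2cccc(Oc3c(OC)cccc3C=O)c2)cc1Oc1ccc(C=O)cc1
F3 | step 14 | macrocyclic stilbene, marchantin C dimethyl ether with CH=CH between rings B and C (geometry not defined) | COc1ccc2cc1Oc1ccc(cc1)C=Cc1cccc(OC)c1Oc1cccc(c1)CC2
F4 | step 11 | rac-5-(2-{3-[2-(2-(tert-butyldimethylsilyloxy)but-3-en-1-yl)-6-methoxyphenoxy]phenyl}ethyl)-2-methoxyphenol | COc1ccc(CCc2cccc(Oc3c(OC)cccc3CC(O[Si](C)(C)C(C)(C)C)C=C)c2)cc1O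
F5 | step 11 | 1,4-dibromobutan-2-yl ether of F4 (mixture of diastereomers) | COc1ccc(CCc2cccc(Oc3c(OC)cccc3CC(O[Si](C)(C)C(C)(C)C)C=C)c2)cc1OC(CBr)CCBr
F6 | step 15 | macrocycle with ring B as 4-acyl-1-aryloxy-1,2-dibromocyclohexane (mixture of diastereomers) | COc1ccc2cc1OC1(Br)CCC(CC1Br)C(=O)Cc1cccc(OC)c1Oc1cccc(c1)CC2
F7 | step 7 | 5-(2-{3-[2-(2,2-dimethoxyethyl)-6-methoxyphenoxy]phenyl}ethyl)-2-methoxyphenol | COc1ccc(CCc2cccc(Oc3c(OC)cccc3CC(OC)OC)c2)cc1O
F0 | step 5 | none | none
A1 | alternative 1 | seco phenol with ring D as a 5-fluoro-2-nitrophenyl unit | COc1ccc(CCc2cc(F)ccc2[N+](=O)[O-])cc1Oc1ccc(CCc2cccc(OC)c2O)cc1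
A2 | alternative 1 | nitro marchantin C dimethyl ether, nitro on ring D para to the new ether | COc1ccc2cc1Oc1ccc(cc1)CCc1cccc(OC)c1Oc1ccc([N+](=O)[O-])c(c1)CC2
A3 | alternative 2 | 22-membered macrocyclic 1,5-diketone with an α-aryloxy ketone | COc1ccc2cc1Oc1ccc(cc1)CCC(=O)CCCC(=O)COc1cccc(c1)CC2
A4 | alternative 2 | 18-membered macrocycle with ring C as 2-aryloxy-3-alkylcyclohex-2-enone | COc1ccc2cc1Oc1ccc(cc1)CCC1=C(C(=O)CCC1)Oc1cccc(c1)CC2
A5 | alternative 3 | seco bis(phenol), ring A 2,6-dibromophenol and ring B 2,6-dichlorophenol | Oc1c(Br)cc(cc1Br)CCc1cccc(c1)Oc1c(OC)cccc1CCc1cc(Cl)c(O)c(Cl)c1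
A6 | alternative 3 | bromo dichloro marchantin C mono methyl ether | Oc1c(Br)cc2cc1Oc1c(Cl)cc(cc1Cl)CCc1cccc(OC)c1Oc1cccc(c1)CC2
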